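The route rests on building ring B of the flavanone unit, a para-disubstituted benzene that carries O3 of the kaempferol unit at C4' and the flavanone C2 at C1', directly on that hindered oxygen. An inverse-demand Diels–Alder reaction of a kaempferol 3-O-ethynyl ether with methyl coumalate, followed by loss of CO2, forms both new C–C bonds, the aromatic ring and the para ester in one operation. The precursor is 7,4'-di-O-benzylkaempferol carrying HC≡C– on O3; O5–H is left free so that its lithium salt shields C4=O while the alkyne is made. The ester carbon then becomes flavanone C2, set S by asymmetric hydrogenation of a flavone.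

Key step: step 6

Assumption: the (R,R) antipode of the ligand SINpEt is taken to give the 2S configuration; the sense of induction is checked on flavone 5 beforehand, and the (S,S) antipode is used with no other change if it proves opposite.

Step 1
Reactants: 1 2',4',6'-trihydroxyacetophenone
Product: 2 1-[2,4-bis(benzyloxy)-6-hydroxyphenyl]ethanone
Conditions: BnBr (2.1 equiv), K2CO3, DMF, rt
Reagents that add atoms: benzyl bromide, BrCc1ccccc1
Why: Williamson etherification: carbonate ionises the two non-chelated phenols for benzylation, while the hydroxyl hydrogen-bonded to the acetyl group is left free for the later ring closures.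

Step 2
Reactants: 2 1-[2,4-bis(benzyloxy)-6-hydroxyphenyl]ethanone, 3 4-(benzyloxy)benzoyl chloride
Product: 5 5,7-bis(benzyloxy)-2-[4-(benzyloxy)phenyl]-4H-chromen-4-one (tri-O-benzylapigenin), via β-diketone 4 (not isolated)
Conditions: LiN(SiMe3)2 (3.2 equiv), THF, −78 to −10 °C; 3, −78 °C to rt; aq. HCl; then TsOH·H2O (cat.), toluene, 80 °C
Reagents that add atoms: none
Why: The lithium dianion of 2 is acylated on carbon by 3 to give the 1,3-diketone directly (the one-flask form of the Baker–Venkataraman synthesis), and acid-catalysed cyclodehydration through the free 6-hydroxyl closes the pyranone ring.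

Step 3
Reactants: 5 tri-O-benzylapigenin
Product: 8 7-(benzyloxy)-2-[4-(benzyloxy)phenyl]-3,5-dihydroxy-4H-chromen-4-one (7,4'-di-O-benzylkaempferol), via 2,3-epoxide 6 (not isolated), via tri-O-benzylkaempferol 7 (not isolated)
Conditions: dimethyldioxirane (acetone solution, excess), CH2Cl2, 0 °C to rt; evaporate; then AcOH–conc. HCl (10:1), rt to 60 °C
Reagents that add atoms: dimethyldioxirane, CC1(C)OO1
Why: Dimethyldioxirane epoxidises the electron-rich C2=C3 bond (racemic epoxide, whose two centres vanish in the next event), acid opens it at the oxocarbenium-stabilised C2 to give the 3-hydroxyflavone, and continued warming in HCl–AcOH removes only the benzyl group on O5, whose cleavage is assisted by chelation to C4=O (selective peri-debenzylation), so that O5–H is available as an internal shield in step 5.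

Step 4
Reactants: 8 7,4'-di-O-benzylkaempferol, 9 trichloroethylene
Product: 10 7-(benzyloxy)-2-[4-(benzyloxy)phenyl]-3-{[(E)-1,2-dichloroethenyl]oxy}-5-hydroxy-4H-chromen-4-one
Conditions: 9 (1.3 equiv), K2CO3 (1.2 equiv), DMF, 60 °C, argon
Reagents that add atoms: none
Why: Carbonate converts 9 into dichloroacetylene in the flask and the more acidic 3-oxide adds to it in trans fashion to give the E-dichlorovinyl ether (nucleophilic vinylation of a phenoxide by trichloroethylene), the chelated 5-hydroxyl being as inert here as in carbonate-mediated alkylations.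

Step 5
Reactants: 10 the (E)-1,2-dichlorovinyl ether
Product: 12 7-(benzyloxy)-2-[4-(benzyloxy)phenyl]-3-(ethynyloxy)-5-hydroxy-4H-chromen-4-one, via chloroethynyl ether 11 (not isolated)
Conditions: LiN(SiMe3)2 (1.1 equiv), THF, −78 °C; n-BuLi (2.2 equiv), −78 to −40 °C; sat. aq. NH4Cl, −78 °C; quick filtration through Et3N-deactivated silica, used at once
Reagents that add atoms: none
Why: The amide base first makes the lithium 5-phenoxide, which turns C4=O into a vinylogous carboxylate that resists organolithium addition, and n-BuLi then removes the vinyl proton, expels chloride to give 11 and exchanges the remaining chlorine for lithium, so that protonation delivers the terminal alkynyl ether (the standard dichlorovinyl ether to alkynyl ether conversion).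

Step 6
Reactants: 12 the 3-O-ethynyl ether, 13 methyl coumalate (methyl 2-oxo-2H-pyran-5-carboxylate)
Product: 15 methyl 4-({7-(benzyloxy)-2-[4-(benzyloxy)phenyl]-5-hydroxy-4-oxo-4H-chromen-3-yl}oxy)benzoate, via bicyclic lactone 14 (not isolated)
Conditions: 13 (2.5 equiv), toluene, 110 °C, sealed tube, argon
Reagents that add atoms: none
Why: The terminal alkyne carbon of 12, made nucleophilic by O3, bonds to C6 of the electron-poor pyranone 13 and the oxygen-bearing alkyne carbon bonds to C3 in an asynchronous inverse-electron-demand [4+2] cycloaddition that gives the bridged lactone 14. At the reaction temperature 14 expels CO2 by a retro-[4+2] step, so the benzene ring appears directly and needs no oxidation. The closest known reaction type is the Diels–Alder/decarboxylation benzannulation of methyl coumalate with alkoxyalkynes and ketene acetals, which gives para-alkoxybenzoates. Ring B is thus closed by cycloaddition across the diene termini C3 and C6 (two new C–C bonds) and aromatised by the cycloreversion; no stereocentre is created, the two bridgehead centres of 14 being lost with CO2. The selectivity required is regiochemical, para against meta, and it is secured by matching polarity: the largest HOMO coefficient lies on the unsubstituted alkyne carbon and the largest LUMO coefficient on C6, which is both the δ-carbon of the pyranone and β to the ester. An alkynyl ether whose oxygen sits on an sp2 carbon has no β-hydrogen for retro-ene loss of ketene, and the hydrogen-bonded 5-hydroxyl is a poor proton donor, so 12 should tolerate the heating that its modest nucleophilicity demands.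

Step 7
Reactants: 15 the 5-hydroxy benzoate
Product: 16 methyl 4-({5,7-bis(benzyloxy)-2-[4-(benzyloxy)phenyl]-4-oxo-4H-chromen-3-yl}oxy)benzoate
Conditions: BnBr (1.5 equiv), K2CO3, KI (cat.), DMF, 60 °C
Reagents that add atoms: benzyl bromide, BrCc1ccccc1
Why: Williamson etherification under warm carbonate conditions caps the chelated 5-hydroxyl, so that no acidic, chelating phenol meets the strongly basic enolate chemistry of step 8 or the ruthenium catalyst of step 9.

Step 8
Reactants: 16 the tri-O-benzyl benzoate, 2 1-[2,4-bis(benzyloxy)-6-hydroxyphenyl]ethanone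
Product: 18 5,7-bis(benzyloxy)-3-{4-[5,7-bis(benzyloxy)-4-oxo-4H-chromen-2-yl]phenoxy}-2-[4-(benzyloxy)phenyl]-4H-chromen-4-one (penta-O-benzyl biflavone), via β-diketone 17 (not isolated)
Conditions: 2 (1.5 equiv), LiN(SiMe3)2 (4.5 equiv), THF, −78 °C to rt; aq. HCl; then TsOH·H2O (cat.), toluene, 80 °C
Reagents that add atoms: none
Why: Crossed Claisen condensation of the lithium dianion of 2 with the non-enolisable benzoate, driven by deprotonation of the 1,3-diketone formed, is followed by acid-catalysed cyclodehydration through the free hydroxyl to the second pyranone ring.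

Step 9
Reactants: 18 the penta-O-benzyl biflavone
Product: 20 5,7-bis(benzyloxy)-3-{4-[(2S)-5,7-bis(benzyloxy)-4-oxochroman-2-yl]phenoxy}-2-[4-(benzyloxy)phenyl]-4H-chromen-4-one, via flavan-4-ol 19 (not isolated)
Conditions: Ru(cod)(2-methylallyl)2 (5 mol %), (R,R)-SINpEt·HBF4 [1,3-bis((R)-1-(1-naphthyl)ethyl)imidazolinium tetrafluoroborate] (10 mol %), KOtBu (12 mol %), toluene, H2 (100 bar), 40 °C; then Dess–Martin periodinane, CH2Cl2, rt
Reagents that add atoms: none
Why: Asymmetric hydrogenation of flavones with this chiral carbene–ruthenium catalyst adds hydrogen to one face of the trisubstituted C2=C3 bond of the 3-unsubstituted pyranone and so sets C2 as S under catalyst control, the tetrasubstituted 3-aryloxy alkene of the other unit being too hindered to react, and Dess–Martin oxidation returns the over-reduced C4 carbinol to the ketone without touching C2.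

Step 10
Reactants: 20 the (2S)-penta-O-benzyl flavanone
Product: 21 3-{4-[(2S)-5,7-dihydroxy-4-oxochroman-2-yl]phenoxy}-5,7-dihydroxy-2-(4-hydroxyphenyl)-4H-chromen-4-one (target)
Conditions: H2 (1 atm), 10% Pd/C, THF–MeOH, rt
Reagents that add atoms: none
Why: Hydrogenolysis over palladium cleaves the five benzyl ethers under neutral conditions, under which the flavanone C2 centre does not epimerise by ring opening and neither pyranone carbonyl nor the flavonol double bond is reduced.

Compound list
1 | 2',4',6'-trihydroxyacetophenone | CC(=O)c1c(O)cc(O)cc1O | starting material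
2 | 1-[2,4-bis(benzyloxy)-6-hydroxyphenyl]ethanone | CC(=O)c1c(O)cc(OCc2ccccc2)cc1OCc1ccccc1 | intermediate
3 | 4-(benzyloxy)benzoyl chloride | O=C(Cl)c1ccc(OCc2ccccc2)cc1 | starting material
4 | 1-[2,4-bis(benzyloxy)-6-hydroxyphenyl]-3-[4-(benzyloxy)phenyl]propane-1,3-dione (not isolated) | O=C(CC(=O)c1c(O)cc(OCc2ccccc2)cc1OCc1ccccc1)c1ccc(OCc2ccccc2)cc1 | intermediate
5 | 5,7-bis(benzyloxy)-2-[4-(benzyloxy)phenyl]-4H-chromen-4-one | O=c1cc(-c2ccc(OCc3ccccc3)cc2)oc2cc(OCc3ccccc3)cc(OCc3ccccc3)c12 | intermediate
6 | 5,7-bis(benzyloxy)-2-[4-(benzyloxy)phenyl]-2,3-epoxychroman-4-one (racemic, not isolated) | O=C1C2OC2(c2ccc(OCc3ccccc3)cc2)Oc2cc(OCc3ccccc3)cc(OCc3ccccc3)c12 | intermediate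
7 | 5,7-bis(benzyloxy)-2-[4-(benzyloxy)phenyl]-3-hydroxy-4H-chromen-4-one (not isolated) | O=c1c(O)c(-c2ccc(OCc3ccccc3)cc2)oc2cc(OCc3ccccc3)cc(OCc3ccccc3)c12 | intermediate
8 | 7-(benzyloxy)-2-[4-(benzyloxy)phenyl]-3,5-dihydroxy-4H-chromen-4-one | O=c1c(O)c(-c2ccc(OCc3ccccc3)cc2)oc2cc(OCc3ccccc3)cc(O)c12 | intermediate
9 | trichloroethylene | ClC=C(Cl)Cl | starting material
10 | 7-(benzyloxy)-2-[4-(benzyloxy)phenyl]-3-{[(E)-1,2-dichloroethenyl]oxy}-5-hydroxy-4H-chromen-4-one | Cl/C=C(/Cl)Oc1c(-c2ccc(OCc3ccccc3)cc2)oc2cc(OCc3ccccc3)cc(O)c2c1=O | intermediate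
11 | 7-(benzyloxy)-2-[4-(benzyloxy)phenyl]-3-[(chloroethynyl)oxy]-5-hydroxy-4H-chromen-4-one (not isolated; lithium 5-phenoxide in the flask) | ClC#COc1c(-c2ccc(OCc3ccccc3)cc2)oc2cc(OCc3ccccc3)cc(O)c2c1=O | intermediate
12 | 7-(benzyloxy)-2-[4-(benzyloxy)phenyl]-3-(ethynyloxy)-5-hydroxy-4H-chromen-4-one | C#COc1c(-c2ccc(OCc3ccccc3)cc2)oc2cc(OCc3ccccc3)cc(O)c2c1=O | intermediate
13 | methyl coumalate (methyl 2-oxo-2H-pyran-5-carboxylate) | COC(=O)c1ccc(=O)oc1 | starting material
14 | methyl 3-oxo-2-oxabicyclo[2.2.2]octa-5,7-diene-6-carboxylate bearing the flavon-3-yloxy group of 12 on C8 (racemic, not isolated) | COC(=O)C1=CC2C(=O)OC1C=C2Oc1c(-c2ccc(OCc3ccccc3)cc2)oc2cc(OCc3ccccc3)cc(O)c2c1=O | intermediate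
15 | methyl 4-({7-(benzyloxy)-2-[4-(benzyloxy)phenyl]-5-hydroxy-4-oxo-4H-chromen-3-yl}oxy)benzoate | COC(=O)c1ccc(Oc2c(-c3ccc(OCc4ccccc4)cc3)oc3cc(OCc4ccccc4)cc(O)c3c2=O)cc1 | intermediate
16 | methyl 4-({5,7-bis(benzyloxy)-2-[4-(benzyloxy)phenyl]-4-oxo-4H-chromen-3-yl}oxy)benzoate | COC(=O)c1ccc(Oc2c(-c3ccc(OCc4ccccc4)cc3)oc3cc(OCc4ccccc4)cc(OCc4ccccc4)c3c2=O)cc1 | intermediate
17 | 1-[2,4-bis(benzyloxy)-6-hydroxyphenyl]-3-[4-({5,7-bis(benzyloxy)-2-[4-(benzyloxy)phenyl]-4-oxo-4H-chromen-3-yl}oxy)phenyl]propane-1,3-dione (not isolated) | O=C(CC(=O)c1c(O)cc(OCc2ccccc2)cc1OCc1ccccc1)c1ccc(Oc2c(-c3ccc(OCc4ccccc4)cc3)oc3cc(OCc4ccccc4)cc(OCc4ccccc4)c3c2=O)cc1 | intermediate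
18 | 5,7-bis(benzyloxy)-3-{4-[5,7-bis(benzyloxy)-4-oxo-4H-chromen-2-yl]phenoxy}-2-[4-(benzyloxy)phenyl]-4H-chromen-4-one | O=c1cc(-c2ccc(Oc3c(-c4ccc(OCc5ccccc5)cc4)oc4cc(OCc5ccccc5)cc(OCc5ccccc5)c4c3=O)cc2)oc2cc(OCc3ccccc3)cc(OCc3ccccc3)c12 | intermediate
19 | 5,7-bis(benzyloxy)-3-{4-[(2S,4S)-5,7-bis(benzyloxy)-4-hydroxychroman-2-yl]phenoxy}-2-[4-(benzyloxy)phenyl]-4H-chromen-4-one (2,4-cis expected; its C4 epimer would serve equally; not isolated) | O[C@H]1C[C@@H](c2ccc(Oc3c(-c4ccc(OCc5ccccc5)cc4)oc4cc(OCc5ccccc5)cc(OCc5ccccc5)c4c3=O)cc2)Oc2cc(OCc3ccccc3)cc(OCc3ccccc3)c21 | intermediate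
20 | 5,7-bis(benzyloxy)-3-{4-[(2S)-5,7-bis(benzyloxy)-4-oxochroman-2-yl]phenoxy}-2-[4-(benzyloxy)phenyl]-4H-chromen-4-one | O=C1C[C@@H](c2ccc(Oc3c(-c4ccc(OCc5ccccc5)cc4)oc4cc(OCc5ccccc5)cc(OCc5ccccc5)c4c3=O)cc2)Oc2cc(OCc3ccccc3)cc(OCc3ccccc3)c21 | intermediate
21 | 3-{4-[(2S)-5,7-dihydroxy-4-oxochroman-2-yl]phenoxy}-5,7-dihydroxy-2-(4-hydroxyphenyl)-4H-chromen-4-one | O=C1C[C@@H](c2ccc(Oc3c(-c4ccc(O)cc4)oc4cc(O)cc(O)c4c3=O)cc2)Oc2cc(O)cc(O)c21 | target

Total step count: 10. Longest linear sequence: 10 steps (1 → 2 → 5 → 8 → 10 → 12 → 15 → 16 → 18 → 20 → 21); compound 2 is used twice, in steps 2 and 8.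

Steps most likely to fail

Most at risk is step 6. The alkynyl ether 12 may oligomerise or be hydrated to the 3-O-acetate before it reacts, dimerisation of 13 may outrun a sluggish cycloaddition, and regiocontrol may erode at the temperature needed. The fallback gives up the ring construction and forms the C3–O–aryl bond directly. It sets out from 8: the 3-oxide (KOtBu, 1.0 equiv, THF, 0 °C to rt) is arylated without metal by bis[4-(methoxycarbonyl)phenyl]iodonium triflate, a diaryl ether synthesis that tolerates crowded and weakly nucleophilic phenoxides. The chelated 5-hydroxyl stays free, so the product is 15 and the route is rejoined at step 7; new compounds on this way: none F0.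

Second is step 9. Hydrogenation may stall on the large polyether substrate, the catalyst may distinguish the two faces poorly, or the second pyranone may be reduced as well. The fallback separates reduction from stereocontrol and sets out from 18. Conjugate hydride addition with LiBH(s-Bu)3 (THF, −78 °C) to the less hindered, 3-unsubstituted pyranone should give the racemic penta-O-benzyl flavanone F1. Kinetic resolution by transfer hydrogenation with Cp*RhCl[(R,R)-TsDPEN] and HCO2H–Et3N (EtOAc, rt), carried slightly beyond half conversion, should reduce the 2R enantiomer to the cis-(2R,4R)-flavan-4-ol F2 and leave the 2S ketone. That ketone is 20, and the route is rejoined at step 10.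

Third is step 5. Butyllithium may still add to the pyranone carbonyl despite the phenoxide shield, or the terminal alkynyl ether may be lost to hydration during isolation. The fallback avoids organolithium reagents and sets out from 10. Hydrodechlorination with Bu3SnH and Pd(PPh3)4 (toluene, rt) should occur at the oxygen-bearing carbon, where oxidative addition of such dichlorovinyl ethers takes place first, and give the (Z)-2-chlorovinyl ether F3 with retention of geometry. Anti-dehydrochlorination with the non-nucleophilic amide KN(SiMe3)2 (3.2 equiv, THF, −78 °C), the classical route from β-halovinyl ethers to alkynyl ethers, should then give 12, where the route is rejoined at step 6.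

Further compounds
F0 | step 6 | none | none
F1 | step 9 | racemic 5,7-bis(benzyloxy)-3-{4-[5,7-bis(benzyloxy)-4-oxochroman-2-yl]phenoxy}-2-[4-(benzyloxy)phenyl]-4H-chromen-4-one | O=C1CC(c2ccc(Oc3c(-c4ccc(OCc5ccccc5)cc4)oc4cc(OCc5ccccc5)cc(OCc5ccccc5)c4c3=O)cc2)Oc2cc(OCc3ccccc3)cc(OCc3ccccc3)c21
F2 | step 9 | 5,7-bis(benzyloxy)-3-{4-[(2R,4R)-5,7-bis(benzyloxy)-4-hydroxychroman-2-yl]phenoxy}-2-[4-(benzyloxy)phenyl]-4H-chromen-4-one | O[C@@H]1C[C@H](c2ccc(Oc3c(-c4ccc(OCc5ccccc5)cc4)oc4cc(OCc5ccccc5)cc(OCc5ccccc5)c4c3=O)cc2)Oc2cc(OCc3ccccc3)cc(OCc3ccccc3)c21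
F3 | step 5 | 7-(benzyloxy)-2-[4-(benzyloxy)phenyl]-3-{[(Z)-2-chloroethenyl]oxy}-5-hydroxy-4H-chromen-4-one | Cl/C=C\Oc1c(-c2ccc(OCc3ccccc3)cc2)oc2cc(OCc3ccccc3)cc(O)c2c1=O
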